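## The problem

- The target is a 2,3,4,7-tetrahydrooxepine (O1, C2 to C7, alkene C5=C6). Its quaternary C2 carries a carboxylic acid and a CH2C(=O)(2,5-dihydroxyphenyl) arm, and C6 carries an (E)-5-hydroxy-4-methylpent-3-enyl chain.
- A seven-membered ether with a trisubstituted alkene and an allylic O–CH2 (C7) is slow to close directly, so the ring is better made by enlarging a smaller one.
- C2 (R) is the only stereocentre. It is fully substituted and oxygen-bearing, nothing else in the molecule can induce it, and once made it cannot epimerise. The (E) side-chain alkene is independent of it.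
- Stereocentres that arise on the way (ring fusion, sulfonyl carbon, carbinol) have no control function and only have to be erased.
- The aryl ketone is a β-alkoxy ketone: enolisation toward C2 expels O1 and opens the ring, after which the ortho-phenol can re-close to a chromanone. An ester enolate at C6 would expel O1 from C7 in the same way, so late intermediates must not see base.
- The hydroquinone is easily oxidised, the two allylic C–O bonds (C7–O1 and the side-chain CH2OH) can ionise in strong acid, and a free hydroxyl γ to the C2 carboxyl lactonises.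
- Three carboxyl-level carbons (the C2 acid, the arm carbonyl, the substituent carbon on C6) have to be told apart.
- The enabling feature is that C5–C6 is a two-carbon unit between C4 and C7. O1, C2, C3, C4 and C7 alone form a 2,3-dihydrofuran whose enol ether is C4=C7, so inserting an alkyne between C4 and C7 enlarges the ring and puts a carbonyl handle on C6.

## Retrosynthesis

**33 to 32.** No skeletal bond is cut; the phenols, the allylic alcohol and the acid are masked as two methoxymethyl ethers, a tetrahydropyranyl ether and a tert-butyl ester. All four are acid-labile so that one acidic operation ends the synthesis, and base, which would open the β-alkoxy ketone, is never needed. The forward step must release the tert-butyl ester without ionising the allylic C–O bonds.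

**32 to 27 and 29.** The bond between the ketone carbon and the aromatic ring is cut. Friedel–Crafts acylation would need a Lewis acid and an acid chloride beside the ring ether, and addition to an ester would compete with the C2 ester. Aryllithium 30, made from symmetric 29 (one step from hydroquinone 28), instead adds to aldehyde 27 and carbinol 31 is oxidised. Aldehyde 27 comes from silyl ether 25 through alcohol 26. The forward reaction must add to an enolisable β-alkoxy aldehyde without opening it.

**25 to 17 and 22.** The side-chain bond between the CH2 on C6 and the next CH2 is cut. A Wittig cut at the trisubstituted alkene would be linear and longer, and a cut at C6 itself would need a C6 halide that the ring-forming step does not provide. This cut uses the carbon delivered on C6 as an allylic bromide (17) and brings the (E)-alkene ready-made in sulfone 22, available from 18 and 19 through 20 and 21. The forward steps are alkylation to 24 and removal of the sulfone without moving the double bond.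

**17 to 15.** Functional-group changes only: bromide 17 from alcohol 16, and 16 from the methyl ester of 15. The forward reduction must distinguish the conjugated methyl ester from the hindered tert-butyl ester.

**15 to 14.** Two hydrogens are removed from C4 and C7. The C5=C6 alkene of 15 is what a 1,4-addition of hydrogen to the diene C4=C5–C6=C7 of 14 leaves behind, and no enolate at C6 is involved.

**14 to 11 and 12 (key disconnection).** C4–C5 and C6–C7 are cut, which takes the C5–C6 unit out of the ring and leaves dihydrofuran 11 and methyl propiolate 12.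
- Ring-closing metathesis at C5=C6 would need two separately built alkenes and etherification of a hindered tertiary alcohol.
- Closure of O1–C7 would be a slow seven-membered etherification.
- The chosen cut reduces the seven-membered ring to a five-membered enol ether plus a commodity alkyne.
- The forward reaction must put the ester on C6 and spare the tert-butyl ester and the silyl ether.

**11 to 10.** O1–C7 is cut. The enol ether is the cycloisomer of terminal alkynol 10, which is shorter than dehydrating a lactol. The forward reaction must make a tertiary, ester-flanked hydroxyl add to the alkyne terminus.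

**10 to 5 and 6.** C2–C3 is cut. The quaternary centre is made by propargylating the enolate (7) of dioxolanone 5 with 6, giving 8; hydrolysis gives 9 and esterification gives 10. Against an asymmetric addition to an α-keto ester, this takes hydroxyl, carboxyl and the two-carbon arm from the chiral pool. The forward alkylation must replace hydrogen with retention.

**5 to 1 and 2.** (R)-Malic acid 1 and pivalaldehyde 2 give dioxolanone acid 3. This ties up the α-hydroxy acid and leaves the other carboxyl free for reduction to 4 and silylation to 5, which settles the differentiation of the C2 carboxyl from the arm at the outset.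

## Roads not taken

**Alternative 1: late aryne insertion into the arm acid.**
- Cut: the ketone–aryl bond and the aryl C–O bond of the ortho-phenol, at the very end, so the ring arrives as an aryne.
- Forward step: CsF releases a 3-bromo-4-(methoxymethoxy)benzyne from silyl triflate A3. The carboxylate of acid A2 adds to the aryne carbon remote from bromine, and the aryl anion takes over the acyl group, giving ortho-hydroxyaryl ketone A1.
- Merits: ketone and free ortho-phenol are made together from the acid oxidation level, no organolithium meets the tert-butyl ester, and no carbinol forms that could lactonise.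
- Weak points: arynes undergo ene reactions with trisubstituted alkenes, and A2 has two. The insertion needs hot fluoride, a basic medium in which the new β-alkoxy ketone can lose O1 and re-close through the phenoxide. The bromine must be removed afterwards without touching the alkenes, and A3 is itself a multi-step arene.
- Comparison: this road leaves the oxepine unsolved, since A2 needs the same ring construction, so it competes only with steps 17 to 21. There it would be about as long and is arguably the more elegant. The chosen sequence sets against it that every operation runs at or below room temperature, without base, and is indifferent to the alkenes.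

**Alternative 2: ring closure at C4–C5 by electroreductive decarboxylative alkenylation.**
- Cut: the ring bond C4–C5.
- Forward step: N-acyloxyphthalimide A5, which carries the (Z)-alkenyl iodide on the ether side, is electrolysed at constant current with NiCl2 and 2,2'-bipyridine (zinc anode). Loss of CO2 gives the C4 radical, nickel joins it to C5, and oxepine A4 closes with the alkene and the whole side chain in place.
- Merits: the alkene position is fixed by the iodide and the side chain comes in as a building block, so ester reduction, bromination, sulfone coupling and desulfonylation disappear. After the quaternary centre this road would probably be the shorter one.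
- Weak points: A5 needs a geometrically defined trisubstituted alkenyl iodide and O-alkylation of a hindered tertiary α-hydroxy ester. A primary radical must be captured by nickel and close a seven-membered ring against 6-exo addition to C6, hydrogen abstraction and dimerisation. Such couplings are established between two molecules, not for medium-ring closure, so the step is no better precedented than the chosen one.
- Comparison: the chosen plan takes C5 and C6 from a commodity alkyne, lets enol ether polarity rather than competing radical rates set the regiochemistry, needs no stereodefined alkene in 11, and is driven by loss of cyclobutene strain.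

**Alternative 3: oxygen insertion by Baeyer–Villiger oxidation.**
- Cut: O1–C2 and, formally, O1–C7; the ring oxygen is inserted last into a cyclohexanone.
- Forward step: ketone A7 with CF3CO3H buffered by Na2HPO4; the fully substituted carbon migrates with retention and lactone A6 results.
- Merits: this is one of the most dependable ring enlargements, the migrating carbon keeps its configuration, and A7 belongs to a well-studied class of 2-alkylated β-keto esters. In certainty of the key step this road is clearly ahead.
- Weak points: the stereocentre of A7 needs an asymmetric alkylation instead of the chiral pool. The migrating carbon bears an ester, which lowers its migratory aptitude. Above all, A6 has the wrong functionality: C7 is a lactone carbonyl that must be reduced to CH2 beside a tert-butyl ester, and the C5=C6 alkene and the C6 substituent must be added by enolate alkylation and a regioselective dehydrogenation.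
- Comparison: about the same number of operations after the ring is made, with a safer ring-forming step but more oxidation-state corrections. The chosen plan gets C7 at the ether level, the alkene between C5 and C6 and a carbon handle on C6 from the ring-forming event itself, at the price of a key step that still has to be proven.

Key step: step 8

Remark: the tetrahydropyranyl ethers (22 to 27, 31, 32) are carried as mixtures of epimers at the acetal carbon, and 13, 24 and 31 as mixtures at their transient centres; the SMILES leave these centres open, and none of them survives into 33.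

Abbreviations in names: TBDPS = tert-butyldiphenylsilyl, THP = tetrahydro-2H-pyran-2-yl, MOM = methoxymethyl.

## Route

Step 1
Reactants: 1 (R)-malic acid; 2 pivalaldehyde
Product: 3 2-[(2R,4R)-2-tert-butyl-5-oxo-1,3-dioxolan-4-yl]acetic acid
Conditions: p-TsOH (cat.), H2SO4 (cat.), pentane, reflux, Dean–Stark trap; recrystallisation
Reagents that add atoms: none
Why: Acid-catalysed acetalisation engages the α-hydroxy acid unit (five-membered dioxolanone rather than the six-membered alternative with the other carboxyl); the acetal centre is set under equilibrating conditions cis to the CH2CO2H group and the cis isomer is secured by crystallisation.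

Step 2
Reactants: 3 2-[(2R,4R)-2-tert-butyl-5-oxo-1,3-dioxolan-4-yl]acetic acid
Product: 4 (2R,5R)-2-tert-butyl-5-(2-hydroxyethyl)-1,3-dioxolan-4-one
Conditions: BH3·THF, THF, 0 → 20 °C; MeOH quench
Reagents that add atoms: none
Why: Borane reduces the free acid through its acyloxyborane much faster than the dioxolanone carbonyl; the alcohol is silylated at once because it can transacylate onto the ring carbonyl.

Step 3
Reactants: 4 (2R,5R)-2-tert-butyl-5-(2-hydroxyethyl)-1,3-dioxolan-4-one
Product: 5 (2R,5R)-2-tert-butyl-5-[2-(TBDPS-oxy)ethyl]-1,3-dioxolan-4-one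
Conditions: TBDPSCl, imidazole, CH2Cl2, 0 °C
Reagents that add atoms: tert-butyl(chloro)diphenylsilane, CC(C)(C)[Si](Cl)(c1ccccc1)c1ccccc1
Why: Standard silylation of a primary alcohol; the bulky silyl ether is chosen to withstand the enolate, the Lewis acid of step 8 and the hydride reagents that follow.

Step 4
Reactants: 5 (2R,5R)-2-tert-butyl-5-[2-(TBDPS-oxy)ethyl]-1,3-dioxolan-4-one; 6 3-bromo-1-(trimethylsilyl)prop-1-yne
Product: 8 (2R,5R)-2-tert-butyl-5-[2-(TBDPS-oxy)ethyl]-5-[3-(trimethylsilyl)prop-2-yn-1-yl]-1,3-dioxolan-4-one, via lithium dioxolanone enolate 7 (not isolated)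
Conditions: LiN(SiMe3)2, THF, −78 °C; then 6, −78 → −40 °C
Reagents that add atoms: none
Why: Enolate alkylation of a chiral dioxolanone (self-regeneration of the stereocentre): the electrophile enters anti to the tert-butyl group on the acetal carbon, so the propargyl group takes the place of the hydrogen with net retention and the quaternary centre is R; the silyl cap on the bromide blocks SN2′ attack and acetylide formation.

Step 5
Reactants: 8 (2R,5R)-2-tert-butyl-5-[2-(TBDPS-oxy)ethyl]-5-[3-(trimethylsilyl)prop-2-yn-1-yl]-1,3-dioxolan-4-one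
Product: 9 (2R)-2-[2-(TBDPS-oxy)ethyl]-2-hydroxypent-4-ynoic acid
Conditions: LiOH, THF/MeOH/H2O, 20 → 40 °C; then 1 M HCl to pH 3, 0 °C
Reagents that add atoms: lithium hydroxide, [Li+].[OH-]
Why: Saponification of the acylal-type lactone releases pivalaldehyde and the tertiary α-hydroxy acid, and the same basic medium cleaves the alkynyl C–Si bond; the quaternary centre cannot epimerise.

Step 6
Reactants: 9 (2R)-2-[2-(TBDPS-oxy)ethyl]-2-hydroxypent-4-ynoic acid
Product: 10 tert-butyl (2R)-2-[2-(TBDPS-oxy)ethyl]-2-hydroxypent-4-ynoate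
Conditions: O-tert-butyl-N,N'-diisopropylisourea, CH2Cl2, 20 °C
Reagents that add atoms: O-tert-butyl-N,N'-diisopropylisourea, CC(C)NC(=NC(C)C)OC(C)(C)C
Why: tert-Butyl transfer from the protonated isourea to the carboxylate is an O-alkylation, so it is insensitive to hindrance at the acyl carbon and leaves the tertiary alcohol free.

Step 7
Reactants: 10 tert-butyl (2R)-2-[2-(TBDPS-oxy)ethyl]-2-hydroxypent-4-ynoate
Product: 11 tert-butyl (2R)-2-[2-(TBDPS-oxy)ethyl]-2,3-dihydrofuran-2-carboxylate
Conditions: Mo(CO)6 (25 mol%), Et3N, Et2O, hν (350 nm), 20 °C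
Reagents that add atoms: none
Why: Alkynol cycloisomerisation through a molybdenum vinylidene: photogenerated Et3N·Mo(CO)5 converts the terminal alkyne into the vinylidene, the hydroxyl adds to its electrophilic carbon (net endo closure to the five-membered ring) and protodemetalation gives the enol ether; the reaction type is established for secondary and tertiary but-3-yn-1-ols.

Step 8
Reactants: 11 tert-butyl (2R)-2-[2-(TBDPS-oxy)ethyl]-2,3-dihydrofuran-2-carboxylate; 12 methyl propiolate
Product: 14 2-tert-butyl 6-methyl (2R)-2-[2-(TBDPS-oxy)ethyl]-2,3-dihydrooxepine-2,6-dicarboxylate, via oxabicycloheptene diester 13 (not isolated)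
Conditions: 12 (2 equiv), EtAlCl2 (30 mol%), CH2Cl2, −78 → 20 °C; then Et3N, PhMe, 80 °C
Reagents that add atoms: none
Why: Proposed new method: EtAlCl2 binds the propiolate carbonyl, the nucleophilic enol ether carbon C4 (oxepine numbering) adds to the alkyne terminus, and the O1-stabilised oxocarbenium ion at C7 is captured by the α-carbon of the aluminium allenolate in a 4-exo-trig closure, which gives cyclobutene 13 with the new bonds C4–C5 and C6–C7. Because the donor O1 and the acceptor ester flank the fusion bond C4–C7, that bond breaks on warming through an oxocarbenium/dienolate pair that collapses to the dienol ether, a formal 4π ring opening in which the seven-membered ring arises by enlargement of the five-membered one and not by a direct closure. The closest known reaction type is the Lewis-acid [2+2] addition of propiolates to silyl enol ethers followed by thermal opening of the cyclobutene, a two-carbon ring expansion of cyclic ketones; an endocyclic enol ether has not been used in this way. The two ring-fusion centres of 13 are cis by necessity, form as a mixture relative to C2 and both vanish on opening; C2 is insulated by C3 and is untouched. The step needs regioselectivity, which the enol ether polarity secures by joining the ester-bearing alkyne carbon to the oxygen-bearing C7 so that the ester ends on C6. It also needs ring closure to outrun proton transfer within the zwitterion and cationic oligomerisation of the enol ether, for which low temperature, excess propiolate and a substoichiometric Lewis acid are chosen. The tert-butyl ester and the silyl ether are the groups most exposed to the Lewis acid, hence the low loading and the amine quench before heating.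

Step 9
Reactants: 14 2-tert-butyl 6-methyl (2R)-2-[2-(TBDPS-oxy)ethyl]-2,3-dihydrooxepine-2,6-dicarboxylate
Product: 15 2-tert-butyl 6-methyl (2R)-2-[2-(TBDPS-oxy)ethyl]-2,3,4,7-tetrahydrooxepine-2,6-dicarboxylate
Conditions: Cr(CO)3(η6-naphthalene) (20 mol%), H2 (5 atm), THF, 45 °C
Reagents that add atoms: none
Why: Tricarbonylchromium-catalysed 1,4-hydrogenation: the diene, held s-cis by the ring, binds η4 to the Cr(CO)3 fragment and takes one hydrogen at each terminus (C4 and C7), leaving the C5=C6 bond; monoenes are not reduced and no enolate is formed that could expel O1 from C7.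

Step 10
Reactants: 15 2-tert-butyl 6-methyl (2R)-2-[2-(TBDPS-oxy)ethyl]-2,3,4,7-tetrahydrooxepine-2,6-dicarboxylate
Product: 16 tert-butyl (2R)-2-[2-(TBDPS-oxy)ethyl]-6-(hydroxymethyl)-2,3,4,7-tetrahydrooxepine-2-carboxylate
Conditions: iBu2AlH (2.3 equiv), CH2Cl2, −78 °C; aqueous potassium sodium tartrate
Reagents that add atoms: none
Why: iBu2AlH reduces the conjugated methyl ester to the allylic alcohol at −78 °C, while the tert-butyl ester on the fully substituted C2 is too hindered to react.

Step 11
Reactants: 16 tert-butyl (2R)-2-[2-(TBDPS-oxy)ethyl]-6-(hydroxymethyl)-2,3,4,7-tetrahydrooxepine-2-carboxylate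
Product: 17 tert-butyl (2R)-6-(bromomethyl)-2-[2-(TBDPS-oxy)ethyl]-2,3,4,7-tetrahydrooxepine-2-carboxylate
Conditions: CBr4, PPh3, CH2Cl2, 0 °C
Reagents that add atoms: tetrabromomethane, BrC(Br)(Br)Br
Why: Appel reaction: SN2 displacement of the alkoxyphosphonium at the primary allylic carbon under neutral conditions; the bromide is used without storage.

Step 12
Reactants: 18 1-bromo-3-methylbut-2-ene; 19 sodium benzenesulfinate (PhSO2Na)
Product: 20 [(3-methylbut-2-en-1-yl)sulfonyl]benzene
Conditions: DMF, 20 °C
Reagents that add atoms: none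
Why: S-Alkylation of the sulfinate by a primary allylic bromide.

Step 13
Reactants: 20 [(3-methylbut-2-en-1-yl)sulfonyl]benzene
Product: 21 (2E)-2-methyl-4-(phenylsulfonyl)but-2-en-1-ol
Conditions: SeO2 (20 mol%), t-BuOOH, CH2Cl2, 20 °C
Reagents that add atoms: selenium dioxide, O=[Se]=O; tert-butyl hydroperoxide, CC(C)(C)OO
Why: SeO2-catalysed allylic oxidation (ene reaction followed by [2,3]-shift) attacks the methyl group trans to the chain of a trisubstituted alkene, which fixes the (E) geometry of the side chain.

Step 14
Reactants: 21 (2E)-2-methyl-4-(phenylsulfonyl)but-2-en-1-ol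
Product: 22 2-{[(2E)-2-methyl-4-(phenylsulfonyl)but-2-en-1-yl]oxy}tetrahydro-2H-pyran
Conditions: 3,4-dihydro-2H-pyran, pyridinium p-toluenesulfonate (cat.), CH2Cl2, 20 °C
Reagents that add atoms: 3,4-dihydro-2H-pyran, C1=COCCC1
Why: Acid-catalysed acetal formation; the THP ether survives organolithiums, hydride, fluoride and buffered oxidation and falls off in the final acid step.

Step 15
Reactants: 22 2-{[(2E)-2-methyl-4-(phenylsulfonyl)but-2-en-1-yl]oxy}tetrahydro-2H-pyran; 17 tert-butyl (2R)-6-(bromomethyl)-2-[2-(TBDPS-oxy)ethyl]-2,3,4,7-tetrahydrooxepine-2-carboxylate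
Product: 24 tert-butyl (2R)-2-[2-(TBDPS-oxy)ethyl]-6-[(3E)-4-methyl-2-(phenylsulfonyl)-5-(THP-oxy)pent-3-en-1-yl]-2,3,4,7-tetrahydrooxepine-2-carboxylate, via lithiated sulfone 23 (not isolated)
Conditions: n-BuLi, THF, −78 °C; then 17, −78 → −40 °C
Reagents that add atoms: none
Why: Alkylation of an α-sulfonyl allyl anion, the classical sulfone coupling of prenyl units: the anion reacts at the sulfone-bearing carbon with the primary allylic bromide in an SN2 sense; the new sulfonyl-bearing centre is uncontrolled and is removed in step 16.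

Step 16
Reactants: 24 tert-butyl (2R)-2-[2-(TBDPS-oxy)ethyl]-6-[(3E)-4-methyl-2-(phenylsulfonyl)-5-(THP-oxy)pent-3-en-1-yl]-2,3,4,7-tetrahydrooxepine-2-carboxylate
Product: 25 tert-butyl (2R)-2-[2-(TBDPS-oxy)ethyl]-6-[(3E)-4-methyl-5-(THP-oxy)pent-3-en-1-yl]-2,3,4,7-tetrahydrooxepine-2-carboxylate
Conditions: PdCl2(dppp) (5 mol%), LiBHEt3 (2.2 equiv), THF, −20 → 0 °C
Reagents that add atoms: none
Why: Palladium-catalysed reductive desulfonylation: zerovalent palladium ionises the allylic sulfone to a π-allyl complex and hydride is delivered to the less substituted terminus, so the trisubstituted (E)-alkene stays in place; low temperature and limited hydride protect the hindered tert-butyl ester.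

Step 17
Reactants: 25 tert-butyl (2R)-2-[2-(TBDPS-oxy)ethyl]-6-[(3E)-4-methyl-5-(THP-oxy)pent-3-en-1-yl]-2,3,4,7-tetrahydrooxepine-2-carboxylate
Product: 26 tert-butyl (2R)-2-(2-hydroxyethyl)-6-[(3E)-4-methyl-5-(THP-oxy)pent-3-en-1-yl]-2,3,4,7-tetrahydrooxepine-2-carboxylate
Conditions: Bu4NF, AcOH, THF, 0 → 20 °C
Reagents that add atoms: none
Why: Fluoride cleaves the Si–O bond; acetic acid keeps the liberated alkoxide protonated so that it does not close onto the tert-butyl ester as a γ-lactone, and the acetal is unaffected.

Step 18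
Reactants: 26 tert-butyl (2R)-2-(2-hydroxyethyl)-6-[(3E)-4-methyl-5-(THP-oxy)pent-3-en-1-yl]-2,3,4,7-tetrahydrooxepine-2-carboxylate
Product: 27 tert-butyl (2R)-6-[(3E)-4-methyl-5-(THP-oxy)pent-3-en-1-yl]-2-(2-oxoethyl)-2,3,4,7-tetrahydrooxepine-2-carboxylate
Conditions: Dess–Martin periodinane, pyridine, CH2Cl2, 0 → 20 °C
Reagents that add atoms: none
Why: Dess–Martin oxidation under pyridine buffering gives the aldehyde without acid or base strong enough to open the β-alkoxy aldehyde or cleave the acetal.

Step 19
Reactants: 28 hydroquinone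
Product: 29 1,4-bis(methoxymethoxy)benzene
Conditions: MOMCl, i-Pr2NEt, CH2Cl2, 0 → 20 °C
Reagents that add atoms: chloromethyl methyl ether, COCCl
Why: Double O-alkylation of the phenol; the acetal oxygens later direct ortho-lithiation.

Step 20
Reactants: 29 1,4-bis(methoxymethoxy)benzene; 27 tert-butyl (2R)-6-[(3E)-4-methyl-5-(THP-oxy)pent-3-en-1-yl]-2-(2-oxoethyl)-2,3,4,7-tetrahydrooxepine-2-carboxylate
Product: 31 tert-butyl (2R)-2-{2-[2,5-bis(methoxymethoxy)phenyl]-2-hydroxyethyl}-6-[(3E)-4-methyl-5-(THP-oxy)pent-3-en-1-yl]-2,3,4,7-tetrahydrooxepine-2-carboxylate, via aryllithium 30 (not isolated)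
Conditions: 29, n-BuLi, TMEDA, THF, 0 °C; then 27, −78 °C; AcOH quench at −78 °C
Reagents that add atoms: none
Why: Directed ortho-lithiation (all four ring positions are equivalent) and 1,2-addition to the aldehyde at −78 °C; the tert-butyl ester is too hindered to compete, the cold acidic quench keeps the alkoxide from lactonising, and the uncontrolled carbinol centre is oxidised away in step 21.

Step 21
Reactants: 31 tert-butyl (2R)-2-{2-[2,5-bis(methoxymethoxy)phenyl]-2-hydroxyethyl}-6-[(3E)-4-methyl-5-(THP-oxy)pent-3-en-1-yl]-2,3,4,7-tetrahydrooxepine-2-carboxylate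
Product: 32 tert-butyl (2R)-2-{2-[2,5-bis(methoxymethoxy)phenyl]-2-oxoethyl}-6-[(3E)-4-methyl-5-(THP-oxy)pent-3-en-1-yl]-2,3,4,7-tetrahydrooxepine-2-carboxylate
Conditions: Dess–Martin periodinane, pyridine, CH2Cl2, 0 → 20 °C
Reagents that add atoms: none
Why: Dess–Martin oxidation of a secondary benzylic alcohol under buffered, non-basic conditions, so the new β-alkoxy ketone is not enolised.

Step 22
Reactants: 32 tert-butyl (2R)-2-{2-[2,5-bis(methoxymethoxy)phenyl]-2-oxoethyl}-6-[(3E)-4-methyl-5-(THP-oxy)pent-3-en-1-yl]-2,3,4,7-tetrahydrooxepine-2-carboxylate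
Product: 33 (2R)-2-[2-(2,5-dihydroxyphenyl)-2-oxoethyl]-6-[(3E)-5-hydroxy-4-methylpent-3-en-1-yl]-2,3,4,7-tetrahydrooxepine-2-carboxylic acid
Conditions: CF3CO2H/CH2Cl2/H2O (30:65:5), 0 → 20 °C, under argon
Reagents that add atoms: none
Why: Global acidolysis: the aryl methoxymethyl ethers and the THP acetal hydrolyse through oxocarbenium ions and the tert-butyl ester loses isobutene by alkyl–oxygen cleavage, with water trapping the cations; C2 has no hydrogen and cannot epimerise, and acid, unlike base, does not trigger β-elimination of O1 from the ketone.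

## Compound list

1 | (R)-malic acid | O[C@H](CC(=O)O)C(=O)O | starting material
2 | pivalaldehyde | CC(C)(C)C=O | starting material
3 | 2-[(2R,4R)-2-tert-butyl-5-oxo-1,3-dioxolan-4-yl]acetic acid | CC(C)(C)[C@@H]1O[C@H](CC(=O)O)C(=O)O1 | intermediate
4 | (2R,5R)-2-tert-butyl-5-(2-hydroxyethyl)-1,3-dioxolan-4-one | CC(C)(C)[C@@H]1O[C@H](CCO)C(=O)O1 | intermediate
5 | (2R,5R)-2-tert-butyl-5-[2-(tert-butyldiphenylsilyloxy)ethyl]-1,3-dioxolan-4-one | CC(C)(C)[C@@H]1O[C@H](CCO[Si](c2ccccc2)(c2ccccc2)C(C)(C)C)C(=O)O1 | intermediate
6 | 3-bromo-1-(trimethylsilyl)prop-1-yne | C[Si](C)(C)C#CCBr | starting material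
7 | lithium (2R)-2-tert-butyl-5-[2-(tert-butyldiphenylsilyloxy)ethyl]-1,3-dioxol-4-olate (lithium enolate of 5) | CC(C)(C)[C@@H]1OC(CCO[Si](c2ccccc2)(c2ccccc2)C(C)(C)C)=C(O[Li])O1 | intermediate (not isolated)
8 | (2R,5R)-2-tert-butyl-5-[2-(tert-butyldiphenylsilyloxy)ethyl]-5-[3-(trimethylsilyl)prop-2-yn-1-yl]-1,3-dioxolan-4-one | CC(C)(C)[C@@H]1O[C@](CC#C[Si](C)(C)C)(CCO[Si](c2ccccc2)(c2ccccc2)C(C)(C)C)C(=O)O1 | intermediate
9 | (2R)-2-[2-(tert-butyldiphenylsilyloxy)ethyl]-2-hydroxypent-4-ynoic acid | O[C@](CC#C)(CCO[Si](c1ccccc1)(c1ccccc1)C(C)(C)C)C(=O)O | intermediate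
10 | tert-butyl (2R)-2-[2-(tert-butyldiphenylsilyloxy)ethyl]-2-hydroxypent-4-ynoate | O[C@](CC#C)(CCO[Si](c1ccccc1)(c1ccccc1)C(C)(C)C)C(=O)OC(C)(C)C | intermediate
11 | tert-butyl (2R)-2-[2-(tert-butyldiphenylsilyloxy)ethyl]-2,3-dihydrofuran-2-carboxylate | C1=CC[C@@](CCO[Si](c2ccccc2)(c2ccccc2)C(C)(C)C)(C(=O)OC(C)(C)C)O1 | intermediate
12 | methyl propiolate | C#CC(=O)OC | starting material
13 | 3-tert-butyl 7-methyl (3R)-3-[2-(tert-butyldiphenylsilyloxy)ethyl]-2-oxabicyclo[3.2.0]hept-6-ene-3,7-dicarboxylate (cis-fused, both ring-fusion diastereomers) | COC(=O)C1=CC2C[C@@](CCO[Si](c3ccccc3)(c3ccccc3)C(C)(C)C)(C(=O)OC(C)(C)C)OC12 | intermediate (not isolated)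
14 | 2-tert-butyl 6-methyl (2R)-2-[2-(tert-butyldiphenylsilyloxy)ethyl]-2,3-dihydrooxepine-2,6-dicarboxylate | COC(=O)C=1C=CC[C@@](CCO[Si](c2ccccc2)(c2ccccc2)C(C)(C)C)(C(=O)OC(C)(C)C)OC=1 | intermediate
15 | 2-tert-butyl 6-methyl (2R)-2-[2-(tert-butyldiphenylsilyloxy)ethyl]-2,3,4,7-tetrahydrooxepine-2,6-dicarboxylate | COC(=O)C1=CCC[C@@](CCO[Si](c2ccccc2)(c2ccccc2)C(C)(C)C)(C(=O)OC(C)(C)C)OC1 | intermediate
16 | tert-butyl (2R)-2-[2-(tert-butyldiphenylsilyloxy)ethyl]-6-(hydroxymethyl)-2,3,4,7-tetrahydrooxepine-2-carboxylate | OCC1=CCC[C@@](CCO[Si](c2ccccc2)(c2ccccc2)C(C)(C)C)(C(=O)OC(C)(C)C)OC1 | intermediate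
17 | tert-butyl (2R)-6-(bromomethyl)-2-[2-(tert-butyldiphenylsilyloxy)ethyl]-2,3,4,7-tetrahydrooxepine-2-carboxylate | BrCC1=CCC[C@@](CCO[Si](c2ccccc2)(c2ccccc2)C(C)(C)C)(C(=O)OC(C)(C)C)OC1 | intermediate
18 | 1-bromo-3-methylbut-2-ene | CC(C)=CCBr | starting material
19 | sodium benzenesulfinate | [Na+].[O-]S(=O)c1ccccc1 | starting material
20 | [(3-methylbut-2-en-1-yl)sulfonyl]benzene | CC(C)=CCS(=O)(=O)c1ccccc1 | intermediate
21 | (2E)-2-methyl-4-(phenylsulfonyl)but-2-en-1-ol | C/C(=C\CS(=O)(=O)c1ccccc1)CO | intermediate
22 | 2-{[(2E)-2-methyl-4-(phenylsulfonyl)but-2-en-1-yl]oxy}tetrahydro-2H-pyran (racemic acetal) | C/C(=C\CS(=O)(=O)c1ccccc1)COC1CCCCO1 | intermediate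
23 | lithium salt of 22 at the sulfonyl-bearing carbon | C/C(=C\C([Li])S(=O)(=O)c1ccccc1)COC1CCCCO1 | intermediate (not isolated)
24 | tert-butyl (2R)-2-[2-(tert-butyldiphenylsilyloxy)ethyl]-6-[(3E)-4-methyl-2-(phenylsulfonyl)-5-(tetrahydro-2H-pyran-2-yloxy)pent-3-en-1-yl]-2,3,4,7-tetrahydrooxepine-2-carboxylate (epimers at the sulfonyl and acetal carbons) | C/C(=C\C(CC1=CCC[C@@](CCO[Si](c2ccccc2)(c2ccccc2)C(C)(C)C)(C(=O)OC(C)(C)C)OC1)S(=O)(=O)c1ccccc1)COC1CCCCO1 | intermediate
25 | tert-butyl (2R)-2-[2-(tert-butyldiphenylsilyloxy)ethyl]-6-[(3E)-4-methyl-5-(tetrahydro-2H-pyran-2-yloxy)pent-3-en-1-yl]-2,3,4,7-tetrahydrooxepine-2-carboxylate | C/C(=C\CCC1=CCC[C@@](CCO[Si](c2ccccc2)(c2ccccc2)C(C)(C)C)(C(=O)OC(C)(C)C)OC1)COC1CCCCO1 | intermediate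
26 | tert-butyl (2R)-2-(2-hydroxyethyl)-6-[(3E)-4-methyl-5-(tetrahydro-2H-pyran-2-yloxy)pent-3-en-1-yl]-2,3,4,7-tetrahydrooxepine-2-carboxylate | C/C(=C\CCC1=CCC[C@@](CCO)(C(=O)OC(C)(C)C)OC1)COC1CCCCO1 | intermediate
27 | tert-butyl (2R)-6-[(3E)-4-methyl-5-(tetrahydro-2H-pyran-2-yloxy)pent-3-en-1-yl]-2-(2-oxoethyl)-2,3,4,7-tetrahydrooxepine-2-carboxylate | C/C(=C\CCC1=CCC[C@@](CC=O)(C(=O)OC(C)(C)C)OC1)COC1CCCCO1 | intermediate
28 | hydroquinone | Oc1ccc(O)cc1 | starting material
29 | 1,4-bis(methoxymethoxy)benzene | COCOc1ccc(OCOC)cc1 | intermediate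
30 | [2,5-bis(methoxymethoxy)phenyl]lithium | [Li]c1cc(OCOC)ccc1OCOC | intermediate (not isolated)
31 | tert-butyl (2R)-2-{2-[2,5-bis(methoxymethoxy)phenyl]-2-hydroxyethyl}-6-[(3E)-4-methyl-5-(tetrahydro-2H-pyran-2-yloxy)pent-3-en-1-yl]-2,3,4,7-tetrahydrooxepine-2-carboxylate (epimers at the carbinol and acetal carbons) | C/C(=C\CCC1=CCC[C@@](CC(O)c2cc(OCOC)ccc2OCOC)(C(=O)OC(C)(C)C)OC1)COC1CCCCO1 | intermediate
32 | tert-butyl (2R)-2-{2-[2,5-bis(methoxymethoxy)phenyl]-2-oxoethyl}-6-[(3E)-4-methyl-5-(tetrahydro-2H-pyran-2-yloxy)pent-3-en-1-yl]-2,3,4,7-tetrahydrooxepine-2-carboxylate | C/C(=C\CCC1=CCC[C@@](CC(=O)c2cc(OCOC)ccc2OCOC)(C(=O)OC(C)(C)C)OC1)COC1CCCCO1 | intermediate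
33 | (2R)-2-[2-(2,5-dihydroxyphenyl)-2-oxoethyl]-6-[(3E)-5-hydroxy-4-methylpent-3-en-1-yl]-2,3,4,7-tetrahydrooxepine-2-carboxylic acid | C/C(=C\CCC1=CCC[C@@](CC(=O)c2cc(O)ccc2O)(C(=O)O)OC1)CO | target

## Step count and least certain steps

Total: 22 steps. Longest linear sequence: 18 steps (steps 1 to 11, 15 to 18 and 20 to 22).

**Step 8 (key step).** The most likely failure is that the zwitterion formed after the first C–C bond transfers a proton or starts cationic oligomerisation of the enol ether instead of closing the four-membered ring. The Lewis acid may also strip the tert-butyl ester, and the cyclobutene may resist opening. The fallback uses only known reactions, sets out from 11 and returns at 15, so that step 9 is bypassed as well. The enol ether is hydrated with pyridinium p-toluenesulfonate in wet THF to tert-butyl (2R)-2-[2-(TBDPS-oxy)ethyl]-5-hydroxytetrahydrofuran-2-carboxylate F1. Wittig methylenation with Ph3P=CH2 opens the lactol to tert-butyl (2R)-2-[2-(TBDPS-oxy)ethyl]-2-hydroxyhex-5-enoate F2. The tertiary alkoxide (NaH) is alkylated with methyl 2-(bromomethyl)acrylate to tert-butyl (2R)-2-[2-(TBDPS-oxy)ethyl]-2-{[2-(methoxycarbonyl)prop-2-en-1-yl]oxy}hex-5-enoate F3. Ring-closing metathesis with the second-generation Grubbs catalyst in toluene at 80 °C then forms the C5=C6 bond and gives 15.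

**Step 9.** The push–pull diene may bind the chromium fragment poorly, so turnover stalls, or the alkene may drift into conjugation with O1. The fallback sets out from 14 and returns at 15. Ionic hydrogenation with Et3SiH and CF3CO2H in CH2Cl2 protonates C4 and delivers hydride to the oxocarbenium carbon C7, as in reductions of allylic oxocarbenium ions. The tert-butyl ester is lost in the same medium, which gives (2R)-2-[2-(TBDPS-oxy)ethyl]-6-(methoxycarbonyl)-2,3,4,7-tetrahydrooxepine-2-carboxylic acid F4. The acid is re-esterified with O-tert-butyl-N,N'-diisopropylisourea to 15.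

**Step 16.** The hydride may attack the tert-butyl ester, or it may be delivered to the other allyl terminus with shift or E/Z scrambling of the side-chain alkene. The fallback sets out from 17 and returns at 25, building the alkene by olefination instead of carrying it through a sulfone:
- LiCH2CN (from MeCN and n-BuLi, THF, −78 °C) displaces the bromide to give tert-butyl (2R)-2-[2-(TBDPS-oxy)ethyl]-6-(2-cyanoethyl)-2,3,4,7-tetrahydrooxepine-2-carboxylate F5.
- iBu2AlH at −78 °C followed by hydrolysis gives tert-butyl (2R)-2-[2-(TBDPS-oxy)ethyl]-6-(3-oxopropyl)-2,3,4,7-tetrahydrooxepine-2-carboxylate F6.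
- Wittig reaction with Ph3P=C(CH3)CO2Et gives tert-butyl (2R)-2-[2-(TBDPS-oxy)ethyl]-6-[(3E)-5-ethoxy-4-methyl-5-oxopent-3-en-1-yl]-2,3,4,7-tetrahydrooxepine-2-carboxylate F7.
- iBu2AlH at −78 °C reduces the ethyl ester to tert-butyl (2R)-2-[2-(TBDPS-oxy)ethyl]-6-[(3E)-5-hydroxy-4-methylpent-3-en-1-yl]-2,3,4,7-tetrahydrooxepine-2-carboxylate F8.
- 3,4-Dihydro-2H-pyran with pyridinium p-toluenesulfonate gives 25.

**Step 20.** The aryllithium may enolise the β-alkoxy aldehyde, which is followed by expulsion of O1 and ring opening, or the carbinolate may close onto the tert-butyl ester. The fallback sets out from 27 and returns at 32, bypassing 31 and step 21. Oxidation with NaClO2, NaH2PO4 and 2-methylbut-2-ene gives 2-[(2R)-2-(tert-butoxycarbonyl)-6-[(3E)-4-methyl-5-(THP-oxy)pent-3-en-1-yl]-2,3,4,7-tetrahydrooxepin-2-yl]acetic acid F9. Carbodiimide coupling with N,O-dimethylhydroxylamine gives tert-butyl (2R)-2-{2-[methoxy(methyl)amino]-2-oxoethyl}-6-[(3E)-4-methyl-5-(THP-oxy)pent-3-en-1-yl]-2,3,4,7-tetrahydrooxepine-2-carboxylate F10. Aryllithium 30 adds to this amide to a chelated tetrahedral intermediate that releases ketone 32 only on work-up.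

**Step 22.** Ester cleavage may be incomplete under acid mild enough to spare the molecule, or the allylic C–O bonds may ionise and the tert-butyl and formaldehyde-derived cations may be captured by the hydroquinone. The fallback sets out from 32 and returns at 33 in two stages of different mechanism. Dilute HCl in THF/i-PrOH removes only the three acetals and gives tert-butyl (2R)-2-[2-(2,5-dihydroxyphenyl)-2-oxoethyl]-6-[(3E)-5-hydroxy-4-methylpent-3-en-1-yl]-2,3,4,7-tetrahydrooxepine-2-carboxylate F11. ZnBr2 in CH2Cl2 then cleaves the tert-butyl ester by chelation-assisted loss of isobutene, without a strong protic acid, and gives 33.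

## Further compounds

F1 | step 8 | tert-butyl (2R)-2-[2-(tert-butyldiphenylsilyloxy)ethyl]-5-hydroxytetrahydrofuran-2-carboxylate (both anomers) | OC1CC[C@@](CCO[Si](c2ccccc2)(c2ccccc2)C(C)(C)C)(C(=O)OC(C)(C)C)O1
F2 | step 8 | tert-butyl (2R)-2-[2-(tert-butyldiphenylsilyloxy)ethyl]-2-hydroxyhex-5-enoate | C=CCC[C@@](CCO[Si](c1ccccc1)(c1ccccc1)C(C)(C)C)(C(=O)OC(C)(C)C)O
F3 | step 8 | tert-butyl (2R)-2-[2-(tert-butyldiphenylsilyloxy)ethyl]-2-{[2-(methoxycarbonyl)prop-2-en-1-yl]oxy}hex-5-enoate | C=CCC[C@@](CCO[Si](c1ccccc1)(c1ccccc1)C(C)(C)C)(C(=O)OC(C)(C)C)OCC(=C)C(=O)OC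
F4 | step 9 | (2R)-2-[2-(tert-butyldiphenylsilyloxy)ethyl]-6-(methoxycarbonyl)-2,3,4,7-tetrahydrooxepine-2-carboxylic acid | COC(=O)C1=CCC[C@@](CCO[Si](c2ccccc2)(c2ccccc2)C(C)(C)C)(C(=O)O)OC1
F5 | step 16 | tert-butyl (2R)-2-[2-(tert-butyldiphenylsilyloxy)ethyl]-6-(2-cyanoethyl)-2,3,4,7-tetrahydrooxepine-2-carboxylate | N#CCCC1=CCC[C@@](CCO[Si](c2ccccc2)(c2ccccc2)C(C)(C)C)(C(=O)OC(C)(C)C)OC1
F6 | step 16 | tert-butyl (2R)-2-[2-(tert-butyldiphenylsilyloxy)ethyl]-6-(3-oxopropyl)-2,3,4,7-tetrahydrooxepine-2-carboxylate | O=CCCC1=CCC[C@@](CCO[Si](c2ccccc2)(c2ccccc2)C(C)(C)C)(C(=O)OC(C)(C)C)OC1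
F7 | step 16 | tert-butyl (2R)-2-[2-(tert-butyldiphenylsilyloxy)ethyl]-6-[(3E)-5-ethoxy-4-methyl-5-oxopent-3-en-1-yl]-2,3,4,7-tetrahydrooxepine-2-carboxylate | CCOC(=O)/C(C)=C/CCC1=CCC[C@@](CCO[Si](c2ccccc2)(c2ccccc2)C(C)(C)C)(C(=O)OC(C)(C)C)OC1
F8 | step 16 | tert-butyl (2R)-2-[2-(tert-butyldiphenylsilyloxy)ethyl]-6-[(3E)-5-hydroxy-4-methylpent-3-en-1-yl]-2,3,4,7-tetrahydrooxepine-2-carboxylate | C/C(=C\CCC1=CCC[C@@](CCO[Si](c2ccccc2)(c2ccccc2)C(C)(C)C)(C(=O)OC(C)(C)C)OC1)CO
F9 | step 20 | 2-[(2R)-2-(tert-butoxycarbonyl)-6-[(3E)-4-methyl-5-(tetrahydro-2H-pyran-2-yloxy)pent-3-en-1-yl]-2,3,4,7-tetrahydrooxepin-2-yl]acetic acid | C/C(=C\CCC1=CCC[C@@](CC(=O)O)(C(=O)OC(C)(C)C)OC1)COC1CCCCO1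
F10 | step 20 | tert-butyl (2R)-2-{2-[methoxy(methyl)amino]-2-oxoethyl}-6-[(3E)-4-methyl-5-(tetrahydro-2H-pyran-2-yloxy)pent-3-en-1-yl]-2,3,4,7-tetrahydrooxepine-2-carboxylate | C/C(=C\CCC1=CCC[C@@](CC(=O)N(C)OC)(C(=O)OC(C)(C)C)OC1)COC1CCCCO1
F11 | step 22 | tert-butyl (2R)-2-[2-(2,5-dihydroxyphenyl)-2-oxoethyl]-6-[(3E)-5-hydroxy-4-methylpent-3-en-1-yl]-2,3,4,7-tetrahydrooxepine-2-carboxylate | C/C(=C\CCC1=CCC[C@@](CC(=O)c2cc(O)ccc2O)(C(=O)OC(C)(C)C)OC1)CO
A1 | alternative 1 | tert-butyl (2R)-2-[2-(2-bromo-6-hydroxy-3-(methoxymethoxy)phenyl)-2-oxoethyl]-6-[(3E)-5-(methoxymethoxy)-4-methylpent-3-en-1-yl]-2,3,4,7-tetrahydrooxepine-2-carboxylate | C/C(=C\CCC1=CCC[C@@](CC(=O)c2c(Br)c(OCOC)ccc2O)(C(=O)OC(C)(C)C)OC1)COCOC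
A2 | alternative 1 | 2-[(2R)-2-(tert-butoxycarbonyl)-6-[(3E)-5-(methoxymethoxy)-4-methylpent-3-en-1-yl]-2,3,4,7-tetrahydrooxepin-2-yl]acetic acid | C/C(=C\CCC1=CCC[C@@](CC(=O)O)(C(=O)OC(C)(C)C)OC1)COCOC
A3 | alternative 1 | 2-bromo-3-(methoxymethoxy)-6-(trimethylsilyl)phenyl trifluoromethanesulfonate | COCOc1ccc([Si](C)(C)C)c(OS(=O)(=O)C(F)(F)F)c1Br
A4 | alternative 2 | tert-butyl (2R)-2-[2-(tert-butyldimethylsilyloxy)ethyl]-6-[(3E)-5-(methoxymethoxy)-4-methylpent-3-en-1-yl]-2,3,4,7-tetrahydrooxepine-2-carboxylate | C/C(=C\CCC1=CCC[C@@](CCO[Si](C)(C)C(C)(C)C)(C(=O)OC(C)(C)C)OC1)COCOC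
A5 | alternative 2 | tert-butyl (2R)-2-[2-(tert-butyldimethylsilyloxy)ethyl]-5-[(1,3-dioxoisoindolin-2-yl)oxy]-2-{[(2Z,5E)-2-(iodomethylidene)-7-(methoxymethoxy)-6-methylhept-5-en-1-yl]oxy}-5-oxopentanoate | I/C=C(\CO[C@](CCC(=O)ON1C(=O)c2ccccc2C1=O)(CCO[Si](C)(C)C(C)(C)C)C(=O)OC(C)(C)C)CC/C=C(\C)COCOC
A6 | alternative 3 | tert-butyl (2R)-2-[2-(tert-butyldimethylsilyloxy)ethyl]-7-oxooxepane-2-carboxylate | O=C1CCCC[C@@](CCO[Si](C)(C)C(C)(C)C)(C(=O)OC(C)(C)C)O1
A7 | alternative 3 | tert-butyl (1S)-1-[2-(tert-butyldimethylsilyloxy)ethyl]-2-oxocyclohexane-1-carboxylate | O=C1CCCC[C@@]1(CCO[Si](C)(C)C(C)(C)C)C(=O)OC(C)(C)C
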